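**Retrosynthetic overview**
1. Target ← desilylation and α-methylenation of a 17-nor macrolide; the 14-membered carbocycle is closed last at C9–C10 by RCM/hydrogenation.
2. Ring A (ε-lactone) is grown from cyclobutanone by three 1,2-shift ring expansions: semipinacol (4→5, sets C11/C12), Baeyer–Villiger (5→6, C12–O with retention), ynolate homologation (6→7, inserts C15).
3. C1–C2: the cyclopentanone enolate of fragment 2 opens the terminal epoxide of fragment 1, which also unveils C3–OH and sets C1.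
4. Fragment 1 (oxolane, C3/C4/C7/C8): Shi bis-epoxidation of an (E,E)-trienol, then a Payne rearrangement/5-exo epoxide-opening cascade. Both fragments use the same Shi ketone.
5. Ring order: oxolane and cyclopentanone (separately) → oxan-2-one → oxepan-2-one → 14-membered carbocycle.

Assumption: cembrane numbering (C1–C20) is used for atom labels; in it the given SMILES is (1R,3S,4R,7S,8R,11R,12R), and but-1-en-3-yne is taken as a commercial solution.

**Route**

Step 1
Reactants: 1 pent-4-yn-1-ol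
Product: 3 (2E)-2-methylhept-2-en-6-ynal, via pent-4-ynal 2 (not isolated)
Conditions: TEMPO (10 mol %), PhI(OAc)2, CH2Cl2, 23 °C; then Ph3P=C(Me)CHO, 40 °C
Reagents that add atoms: 2-(triphenylphosphoranylidene)propanal, CC(C=O)=P(c1ccccc1)(c1ccccc1)c1ccccc1
Why: Oxoammonium oxidation gives the volatile aldehyde, which is trapped in the same flask by Wittig olefination with a stabilised ylide to give the trisubstituted (E)-enal (C7=C8).

Step 2
Reactants: 3 (2E)-2-methylhept-2-en-6-ynal
Product: 4 (3E)-3-methylocta-1,3-dien-7-yne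
Conditions: Ph3PCH3Br, KOt-Bu, THF, 0 °C
Reagents that add atoms: methyltriphenylphosphonium bromide, C[P+](c1ccccc1)(c1ccccc1)c1ccccc1.[Br-]
Why: Wittig methylenation of the enal carbonyl gives the 1,3-diene without touching the (E)-alkene or the alkyne.

Step 3
Reactants: 4 (3E)-3-methylocta-1,3-dien-7-yne
Product: 6 (2E,6E)-3,7-dimethylnona-2,6,8-trien-1-ol, via alkenylalane 5 (not isolated)
Conditions: Me3Al, Cp2ZrCl2 (20 mol %), CH2Cl2, 0 → 23 °C; then n-BuLi, THF, −78 °C; (CH2O)n, → 23 °C; H2O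
Reagents that add atoms: trimethylaluminium, C[Al](C)C; paraformaldehyde (formaldehyde unit), C=O
Why: Negishi zirconium-catalysed syn-carboalumination puts Me on the internal alkyne carbon and Al on the terminus, and the derived aluminate is hydroxymethylated with retention, so C3=C4 is formed as the E isomer only.

Step 4
Reactants: 6 (2E,6E)-3,7-dimethylnona-2,6,8-trien-1-ol
Product: 9 (2R)-2-{(2S,5R)-5-methyl-5-[(2S)-oxiran-2-yl]oxolan-2-yl}but-3-en-2-ol, via bis-epoxy alcohol 7 (not isolated), via Payne isomer 8 (not isolated)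
Conditions: D-fructose-derived Shi ketone (40 mol %), Oxone (2KHSO5·KHSO4·K2SO4), K2CO3, Bu4NHSO4, MeCN/CH2(OMe)2–aq. Na2B4O7 (pH 10.5), 0 °C; then aq. NaOH (to 0.5 M), 23 → 40 °C
Reagents that add atoms: potassium peroxymonosulfate (active part of Oxone), [K+].[O-]S(=O)(=O)OO
Why: Shi asymmetric epoxidation attacks only the two trisubstituted alkenes and gives the (R,R)-epoxides (spiro transition state); base then triggers a Payne rearrangement (O on C2 attacks C3, inversion) and the freed C4 alkoxide opens the vinyl epoxide 5-exo at C7 (inversion), an epoxide-opening cascade that sets 3S,4R,7S,8R and the cis-oxolane.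

Step 5
Reactants: 10 cyclobutanone; 11 but-1-en-3-yne
Product: 13 1-[(2E)-penta-2,4-dien-2-yl]cyclobutan-1-ol, via magnesium alkoxide 12 (not isolated)
Conditions: 11, EtMgBr, THF, 0 °C; 10, 0 → 23 °C; then MeMgBr (3 equiv), CuI (10 mol %), 23 → 50 °C; aq. NH4Cl
Reagents that add atoms: methylmagnesium bromide, C[Mg]Br
Why: Alkynyl Grignard addition followed by copper-catalysed, alkoxide-directed anti-carbomagnesiation of the propargylic alkoxide puts Me on the carbon next to the carbinol and H trans to it, which fixes the E geometry needed in step 6.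

Step 6
Reactants: 13 1-[(2E)-penta-2,4-dien-2-yl]cyclobutan-1-ol
Product: 15 (2R)-2-[(1R)-1-hydroxyprop-2-en-1-yl]-2-methylcyclopentan-1-one, via epoxy cyclobutanol 14 (not isolated)
Conditions: D-fructose-derived Shi ketone (30 mol %), Oxone (2KHSO5·KHSO4·K2SO4), K2CO3, Bu4NHSO4, MeCN/CH2(OMe)2–aq. Na2B4O7 (pH 10.5), −10 °C; extract; then BF3·OEt2 (10 mol %), CH2Cl2, −78 °C
Reagents that add atoms: potassium peroxymonosulfate (active part of Oxone), [K+].[O-]S(=O)(=O)OO
Why: Shi asymmetric epoxidation of the trisubstituted alkene (same ketone and facial sense as step 4) followed by Lewis-acid semipinacol rearrangement, in which a cyclobutane CH2 migrates to C12 anti to the breaking C–O bond, expands the ring to the cyclopentanone and sets the quaternary C12 (R) and the carbinol C11 (R) together.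

Step 7
Reactants: 15 (2R)-2-[(1R)-1-hydroxyprop-2-en-1-yl]-2-methylcyclopentan-1-one
Product: 16 (2R)-2-[(1R)-1-(tert-butyldimethylsilyloxy)prop-2-en-1-yl]-2-methylcyclopentan-1-one
Conditions: TBSOTf, 2,6-lutidine, CH2Cl2, −78 → 0 °C
Reagents that add atoms: tert-butyldimethylsilyl trifluoromethanesulfonate, CC(C)(C)[Si](C)(C)OS(=O)(=O)C(F)(F)F
Why: Silyl triflate protection of the hindered secondary alcohol blocks retro-aldol cleavage in the enolate chemistry that follows.

Step 8
Reactants: 16 (2R)-2-[(1R)-1-(tert-butyldimethylsilyloxy)prop-2-en-1-yl]-2-methylcyclopentan-1-one; 9 (2R)-2-{(2S,5R)-5-methyl-5-[(2S)-oxiran-2-yl]oxolan-2-yl}but-3-en-2-ol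
Product: 17 (2R,5R)-2-[(1R)-1-(tert-butyldimethylsilyloxy)prop-2-en-1-yl]-5-[(2S)-2-hydroxy-2-[(2R,5S)-5-[(2R)-2-hydroxybut-3-en-2-yl]-2-methyloxolan-2-yl]ethyl]-2-methylcyclopentan-1-one
Conditions: 16 (1.5 equiv), LiN(i-Pr)2 (1.5 equiv), THF, −78 °C; then 9, Sc(OTf)3 (10 mol %), −78 → 0 °C; aq. NH4Cl
Reagents that add atoms: none
Why: Sc(OTf)3-catalysed opening of the terminal epoxide at its CH2 by the lithium enolate (C1 is the only enolisable carbon; enolate–epoxide alkylation) forms C1–C2 and unveils C3–OH, with attack anti to the bulky C12 side chain giving the 2,5-trans ketone (C1 R).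

Step 9
Reactants: 17 (γ-hydroxy ketone from step 8)
Product: 18 (2R,5R)-2-[(1R)-1-(tert-butyldimethylsilyloxy)prop-2-en-1-yl]-5-[(2S)-2-[(2R,5S)-5-[(2R)-2-hydroxybut-3-en-2-yl]-2-methyloxolan-2-yl]-2-(triethylsilyloxy)ethyl]-2-methylcyclopentan-1-one
Conditions: Et3SiCl, imidazole, DMF, 0 °C
Reagents that add atoms: chlorotriethylsilane, CC[Si](Cl)(CC)CC
Why: Chlorosilane/imidazole silylation is selective for the secondary C3 hydroxyl over the tertiary C8 hydroxyl and keeps the C3 oxygen from attacking the lactone carbonyl made next.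

Step 10
Reactants: 18 (bis-silyl cyclopentanone from step 9)
Product: 19 (3R,6R)-6-[(1R)-1-(tert-butyldimethylsilyloxy)prop-2-en-1-yl]-3-[(2S)-2-[(2R,5S)-5-[(2R)-2-hydroxybut-3-en-2-yl]-2-methyloxolan-2-yl]-2-(triethylsilyloxy)ethyl]-6-methyloxan-2-one
Conditions: mCPBA (1.3 equiv), NaHCO3, CH2Cl2, 0 → 23 °C
Reagents that add atoms: 3-chloroperoxybenzoic acid, O=C(OO)c1cccc(Cl)c1
Why: Baeyer–Villiger ring expansion in which the quaternary C12 migrates in preference to the secondary C1 and with retention, installing the tertiary C12–O bond; the two oxygen-flanked monosubstituted alkenes are epoxidised far more slowly.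

Step 11
Reactants: 19 (δ-lactone from step 10)
Product: 21 (4R,7R)-7-[(1R)-1-(tert-butyldimethylsilyloxy)prop-2-en-1-yl]-4-[(2S)-2-[(2R,5S)-5-[(2R)-2-hydroxybut-3-en-2-yl]-2-methyloxolan-2-yl]-2-(triethylsilyloxy)ethyl]-7-methyloxepan-2-one, via lithium ynolate 20 (not isolated)
Conditions: CH2Br2, lithium 2,2,6,6-tetramethylpiperidide (3.3 equiv), THF, −78 °C; 19; n-BuLi (3 equiv), −78 → −20 °C; then 2,6-di-tert-butyl-4-methylphenol, −78 → 0 °C; aq. NH4Cl
Reagents that add atoms: dibromomethane, BrCBr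
Why: Proposed new method: homologative ring expansion of a δ-lactone through its ynolate — LiCHBr2 adds to the lactone carbonyl, the adduct opens to the C12 alkoxide and a dibromomethyl ketone enolate, Br/Li exchange gives a carbenoid in which C1 shifts from C16 to the new carbon C15 with retention (1,2-shift) to give ynolate 20, and C-protonation releases a ketene that the internal tertiary alkoxide recaptures to close the seven-membered lactone; the closest known reaction is the Kowalski ester homologation (with ketene lactonisation), which has not been used to ring-expand a lactone.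

Step 12
Reactants: 21 (ε-lactone diene from step 11)
Product: 23 (1R,3S,4R,7S,8R,11R,12R)-11-O-(tert-butyldimethylsilyl)-3-O-(triethylsilyl)-17-norquerciformolide D, via macrocyclic alkene 22 (not isolated)
Conditions: second-generation Grubbs catalyst RuCl2(=CHPh)(PCy3)(1,3-dimesitylimidazolidin-2-ylidene) (10 mol %), toluene (1 mM), 80 °C; then H2 (30 bar), 70 °C
Reagents that add atoms: none
Why: Ring-closing metathesis of the two monosubstituted vinyl groups (initiation helped by the free tertiary allylic hydroxyl) closes the 14-membered carbocycle, and under H2 the ruthenium carbene becomes a hydride catalyst that saturates C9=C10 in the same flask (tandem RCM–hydrogenation), so alkene geometry does not matter.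

Step 13
Reactants: 23 (17-nor macrolide from step 12)
Product: 25 (1R,3S,4R,7S,8R,11R,12R)-11-O-(tert-butyldimethylsilyl)-3-O-(triethylsilyl)querciformolide D, via Mannich base 24 (not isolated)
Conditions: LiN(i-Pr)2 (2.5 equiv), THF, −78 °C; CH2=NMe2+ I−, −78 → 23 °C; then MeI, MeOH; aq. NaHCO3
Reagents that add atoms: N,N-dimethylmethyleneiminium iodide (Eschenmoser's salt), C=[N+](C)C.[I-]
Why: Mannich reaction of the lactone enolate (C15 is the only enolisable position) with Eschenmoser's salt, then N-methylation and E1cB elimination, installs the exo-methylene (α-methylenation).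

Step 14
Reactants: 25 (bis-silyl ether of the target)
Product: 26 querciformolide D
Conditions: HF·pyridine, pyridine, THF, 0 → 23 °C
Reagents that add atoms: none
Why: Buffered fluoride desilylation removes both silyl ethers under conditions too mild for translactonisation onto C3–OH or conjugate addition to the α-methylene lactone.

**Compound list**
1 | pent-4-yn-1-ol | C#CCCCO | starting material
2 | pent-4-ynal | C#CCCC=O | intermediate
3 | (2E)-2-methylhept-2-en-6-ynal | C#CCC/C=C(C)/C=O | intermediate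
4 | (3E)-3-methylocta-1,3-dien-7-yne | C#CCC/C=C(C)/C=C | intermediate
5 | dimethyl[(1E,5E)-2,6-dimethylocta-1,5,7-trien-1-yl]alumane | C[Al](C)/C=C(C)/CC/C=C(C)/C=C | intermediate
6 | (2E,6E)-3,7-dimethylnona-2,6,8-trien-1-ol | OC/C=C(C)/CC/C=C(C)/C=C | intermediate
7 | [(2R,3R)-3-{2-[(2R,3R)-3-ethenyl-3-methyloxiran-2-yl]ethyl}-3-methyloxiran-2-yl]methanol | OC[C@H]1O[C@]1(C)CC[C@H]1O[C@]1(C)C=C | intermediate
8 | (2R)-4-[(2R,3R)-3-ethenyl-3-methyloxiran-2-yl]-2-[(2S)-oxiran-2-yl]butan-2-ol | C1O[C@@H]1[C@](C)(O)CC[C@H]1O[C@]1(C)C=C | intermediate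
9 | (2R)-2-{(2S,5R)-5-methyl-5-[(2S)-oxiran-2-yl]oxolan-2-yl}but-3-en-2-ol | C1O[C@@H]1[C@@]2(C)CC[C@H](O2)[C@](C)(O)C=C | intermediate
10 | cyclobutanone | O=C1CCC1 | starting material
11 | but-1-en-3-yne | C=CC#C | starting material
12 | bromomagnesium 1-(but-3-en-1-yn-1-yl)cyclobutan-1-olate | C=CC#CC1(CCC1)O[Mg]Br | intermediate
13 | 1-[(2E)-penta-2,4-dien-2-yl]cyclobutan-1-ol | C=C/C=C(C)/C1(O)CCC1 | intermediate
14 | 1-[(2S,3R)-3-ethenyl-2-methyloxiran-2-yl]cyclobutan-1-ol | OC1(CCC1)[C@@]1(C)O[C@@H]1C=C | intermediate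
15 | (2R)-2-[(1R)-1-hydroxyprop-2-en-1-yl]-2-methylcyclopentan-1-one | O=C1CCC[C@]1(C)[C@H](O)C=C | intermediate
16 | (2R)-2-[(1R)-1-(tert-butyldimethylsilyloxy)prop-2-en-1-yl]-2-methylcyclopentan-1-one | O=C1CCC[C@]1(C)[C@H](O[Si](C)(C)C(C)(C)C)C=C | intermediate
17 | (2R,5R)-2-[(1R)-1-(tert-butyldimethylsilyloxy)prop-2-en-1-yl]-5-[(2S)-2-hydroxy-2-[(2R,5S)-5-[(2R)-2-hydroxybut-3-en-2-yl]-2-methyloxolan-2-yl]ethyl]-2-methylcyclopentan-1-one | O=C1[C@@H](C[C@H](O)[C@@]2(C)CC[C@H](O2)[C@](C)(O)C=C)CC[C@]1(C)[C@H](O[Si](C)(C)C(C)(C)C)C=C | intermediate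
18 | 3-O-triethylsilyl ether of 17 | O=C1[C@@H](C[C@H](O[Si](CC)(CC)CC)[C@@]2(C)CC[C@H](O2)[C@](C)(O)C=C)CC[C@]1(C)[C@H](O[Si](C)(C)C(C)(C)C)C=C | intermediate
19 | (3R,6R)-6-[(1R)-1-(tert-butyldimethylsilyloxy)prop-2-en-1-yl]-3-[(2S)-2-[(2R,5S)-5-[(2R)-2-hydroxybut-3-en-2-yl]-2-methyloxolan-2-yl]-2-(triethylsilyloxy)ethyl]-6-methyloxan-2-one | O=C1O[C@@](C)([C@H](O[Si](C)(C)C(C)(C)C)C=C)CC[C@@H]1C[C@H](O[Si](CC)(CC)CC)[C@@]2(C)CC[C@H](O2)[C@](C)(O)C=C | intermediate
20 | trilithium salt of the ring-opened ynolate (LiO–C16≡C15–C1, C12–OLi, C8–OLi) | [Li]OC#C[C@@H](C[C@H](O[Si](CC)(CC)CC)[C@@]1(C)CC[C@H](O1)[C@](C)(O[Li])C=C)CC[C@@](C)(O[Li])[C@H](O[Si](C)(C)C(C)(C)C)C=C | intermediate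
21 | (4R,7R)-7-[(1R)-1-(tert-butyldimethylsilyloxy)prop-2-en-1-yl]-4-[(2S)-2-[(2R,5S)-5-[(2R)-2-hydroxybut-3-en-2-yl]-2-methyloxolan-2-yl]-2-(triethylsilyloxy)ethyl]-7-methyloxepan-2-one | O=C1O[C@@](C)([C@H](O[Si](C)(C)C(C)(C)C)C=C)CC[C@@H](C1)C[C@H](O[Si](CC)(CC)CC)[C@@]2(C)CC[C@H](O2)[C@](C)(O)C=C | intermediate
22 | 9,10-didehydro derivative of 23 (E/Z mixture) | C1C(=O)O[C@]2(C)CC[C@@H]1C[C@H](O[Si](CC)(CC)CC)[C@@]1(C)CC[C@H](O1)[C@](C)(O)C=C[C@H]2O[Si](C)(C)C(C)(C)C | intermediate
23 | (1R,3S,4R,7S,8R,11R,12R)-11-O-(tert-butyldimethylsilyl)-3-O-(triethylsilyl)-17-norquerciformolide D (C15 is CH2) | C1C(=O)O[C@]2(C)CC[C@@H]1C[C@H](O[Si](CC)(CC)CC)[C@@]1(C)CC[C@H](O1)[C@](C)(O)CC[C@H]2O[Si](C)(C)C(C)(C)C | intermediate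
24 | 15-[(dimethylamino)methyl] derivative of 23 (C15 epimers) | CN(C)CC1C(=O)O[C@]2(C)CC[C@@H]1C[C@H](O[Si](CC)(CC)CC)[C@@]1(C)CC[C@H](O1)[C@](C)(O)CC[C@H]2O[Si](C)(C)C(C)(C)C | intermediate
25 | (1R,3S,4R,7S,8R,11R,12R)-11-O-(tert-butyldimethylsilyl)-3-O-(triethylsilyl)querciformolide D | C=C1C(=O)O[C@]2(C)CC[C@@H]1C[C@H](O[Si](CC)(CC)CC)[C@@]1(C)CC[C@H](O1)[C@](C)(O)CC[C@H]2O[Si](C)(C)C(C)(C)C | intermediate
26 | querciformolide D | C=C1C(=O)O[C@]2(C)CC[C@@H]1C[C@H](O)[C@@]1(C)CC[C@H](O1)[C@](C)(O)CC[C@H]2O | target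

**Step count and risks**

Total steps: 14. Longest linear sequence: 11 steps (steps 1–4, then 8–14).

The three steps most likely to fail:

Step 11 (the new ynolate ring expansion). The lactone may enolise instead of accepting LiCHBr2, the C11 silyl group may migrate to the C12 alkoxide, or the ketene may be captured intermolecularly. The fallback uses known chemistry, sets out from 18 and replaces steps 10 and 11. Me3Al-promoted one-carbon homologation with Me3SiCHN2 (CH2Cl2, −78 → −20 °C), in which the less substituted α-carbon C1 migrates with retention, gives the 6-(trimethylsilyl)cyclohexanone analogue of 18 F1. K2CO3 in MeOH removes the C-silyl group to give the ring-A cyclohexanone F2. Baeyer–Villiger oxidation of this ketone (mCPBA, NaHCO3; C12 migrates) gives 21, where the route is rejoined.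

Step 8 (enolate–epoxide union and C1 configuration). A hindered ketone enolate may react sluggishly with the epoxide or give a poor trans:cis ratio. The fallback sets out from 16. Condensation with Me2NNH2 (AcOH cat., EtOH, 80 °C) gives the N,N-dimethylhydrazone of 16 F3. Its lithium azaenolate (LiN(i-Pr)2, THF, 0 °C) opens epoxide 9 without a Lewis acid (hydrazone alkylation with an oxirane) to give the N,N-dimethylhydrazone of 17 F4. CuCl2 in aqueous THF at pH 7 releases 17, where the route is rejoined. A minor C1 epimer carried forward can be corrected at 19 by base equilibration, since the 3,6-trans diequatorial δ-lactone is favoured.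

Step 5 (copper-catalysed methylmagnesiation of the enynyl alkoxide). Methyl Grignard reagents add slowly in this reaction and the conjugated enyne may give allenic by-products. The fallback sets out from 10 and 11. The lithium acetylide of 11 (n-BuLi, THF, −78 °C) adds to 10 to give the isolated enynol 1-(but-3-en-1-yn-1-yl)cyclobutan-1-ol F5. trans-Hydroalumination with LiAlH4/AlCl3 (60:1), which places aluminium on the carbon next to the carbinol, followed by I2 gives 1-[(1Z)-1-iodobuta-1,3-dien-1-yl]cyclobutan-1-ol F6. Me2CuLi replaces iodine by methyl with retention to give 13, where the route is rejoined.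

Further compounds
F1 | step 11 | (2R,5R)-2-[(1R)-1-(tert-butyldimethylsilyloxy)prop-2-en-1-yl]-5-[(2S)-2-[(2R,5S)-5-[(2R)-2-hydroxybut-3-en-2-yl]-2-methyloxolan-2-yl]-2-(triethylsilyloxy)ethyl]-2-methyl-6-(trimethylsilyl)cyclohexan-1-one | O=C1C([Si](C)(C)C)[C@@H](C[C@H](O[Si](CC)(CC)CC)[C@@]2(C)CC[C@H](O2)[C@](C)(O)C=C)CC[C@]1(C)[C@H](O[Si](C)(C)C(C)(C)C)C=C
F2 | step 11 | (2R,5R)-2-[(1R)-1-(tert-butyldimethylsilyloxy)prop-2-en-1-yl]-5-[(2S)-2-[(2R,5S)-5-[(2R)-2-hydroxybut-3-en-2-yl]-2-methyloxolan-2-yl]-2-(triethylsilyloxy)ethyl]-2-methylcyclohexan-1-one | O=C1C[C@@H](C[C@H](O[Si](CC)(CC)CC)[C@@]2(C)CC[C@H](O2)[C@](C)(O)C=C)CC[C@]1(C)[C@H](O[Si](C)(C)C(C)(C)C)C=C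
F3 | step 8 | N,N-dimethylhydrazone of 16 | CN(C)N=C1CCC[C@]1(C)[C@H](O[Si](C)(C)C(C)(C)C)C=C
F4 | step 8 | N,N-dimethylhydrazone of 17 | CN(C)N=C1[C@@H](C[C@H](O)[C@@]2(C)CC[C@H](O2)[C@](C)(O)C=C)CC[C@]1(C)[C@H](O[Si](C)(C)C(C)(C)C)C=C
F5 | step 5 | 1-(but-3-en-1-yn-1-yl)cyclobutan-1-ol | C=CC#CC1(O)CCC1
F6 | step 5 | 1-[(1Z)-1-iodobuta-1,3-dien-1-yl]cyclobutan-1-ol | C=C/C=C(I)/C1(O)CCC1
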